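A direct plan would start from comenic acid A1 and grow ring A onto its 4-pyranone: A1 would be esterified, triflated and benzylated at C5 by Negishi coupling to pyranone ester A2.
A2 would be saponified and taken through its acid chloride to diazo ketone A3.
Irradiation of A3 with siloxyalkyne A4 (photo-Wolff, [2+2], 4π opening, 6π closure) would give chromone A5; methylation of the C5–OH, desilylation to A6 and Duff formylation at C8 would finish.
Weakest points:
- The benzannulation of A3 would have to close onto C3 of a 4-pyranone, a photoactive ring for which this cascade is not known, and it would come only after a six-step linear run-up.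
- The run-up itself would expose an electrophilic 4-pyranone to hydroxide-type nucleophiles and to a 1,3-dipole, a long linear effort for a ring A whose pattern can be bought as an arene.
- The endgame would spend three steps (methylation of a chelated OH, desilylation, formylation in hot acid on the finished chromone) to add one carbon, with the product at risk.

**Retrosynthetic overview**
Ring A is bought as 2-methylphloroglucinol. The C8 formyl group goes on first and acts as control element: the hydroxyl para to it (future C5–O) lies outside its chelate and is methylated alone, and the single ring C–H left (future C4a) takes iodine.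
Key disconnection: ring C is cut at C4a–C4, C4–C3 and O1–C2 into the aryl iodide, carbon monoxide (the isolated carbonyl carbon C4) and 4-methoxyphenylallene (C2, C3, the benzylic carbon and ring B). One palladium-catalysed carbonylative annulation joins the three.
Ring order: A (bought), then C (key step); a rhodium-catalysed shift of the exocyclic double bond into ring C ends the route.
The design needs no protecting group, no diazo or photochemical step, and no methylation or formylation once the chromone exists; the risk sits in the key step.

Key step: step 5

Remark: 2-methylphloroglucinol and 4-ethynylanisole are taken as commercial. Chromone numbering (O1, C2, C3, C4, C4a, C5 to C8, C8a) is used for all intermediates; ring A is the benzene ring of the chromone, ring B the anisyl ring, ring C the pyranone ring. The target has no stereocentre.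

Step 1
Reactants: 1 2-methylphloroglucinol (2,4,6-trihydroxytoluene)
Product: 3 2,4,6-trihydroxy-3-methylbenzaldehyde, via iminium chloride 2 (not isolated)
Conditions: POCl3 (1.1 equiv), DMF (1.2 equiv), EtOAc, 0 → 25 °C; then H2O, 50 °C
Reagents that add atoms: N,N-dimethylformamide (CN(C)C=O); water (O)
Why: Vilsmeier–Haack formylation, in which the chloroiminium ion attacks one of the two equivalent free positions of the phloroglucinol ring, the iminium salt 2 is too electron-poor for a second attack, and water hydrolyses it to the aldehyde whose carbon becomes the C8 formyl group.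

Step 2
Reactants: 3 2,4,6-trihydroxy-3-methylbenzaldehyde
Product: 4 2,6-dihydroxy-4-methoxy-3-methylbenzaldehyde
Conditions: MeI (1.05 equiv), K2CO3 (1.0 equiv), acetone, 0 → 25 °C
Reagents that add atoms: iodomethane (CI)
Why: Williamson etherification under acidity control, since the hydroxyl para to the formyl group (future C5–O) is the most acidic of the three and the only one that cannot join the hydrogen-bond chelate of the aldehyde oxygen, so that one equivalent of base and MeI should methylate it alone, as in the known 4-O-monoalkylation of 2,4,6-trihydroxyaryl aldehydes and ketones.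

Step 3
Reactants: 4 2,6-dihydroxy-4-methoxy-3-methylbenzaldehyde
Product: 5 2,6-dihydroxy-3-iodo-4-methoxy-5-methylbenzaldehyde
Conditions: NIS (1.05 equiv), MeCN, 0 → 25 °C, dark
Reagents that add atoms: N-iodosuccinimide (O=C1CCC(=O)N1I)
Why: electrophilic aromatic iodination of an activated phenol at the only ring C–H left (future C4a), which lies ortho to OH, ortho to OMe and para to OH, so that the site is fixed by the substitution pattern and the aldehyde is not touched.

Step 4
Reactants: 6 4-ethynylanisole (1-ethynyl-4-methoxybenzene)
Product: 8 1-methoxy-4-(propa-1,2-dien-1-yl)benzene (4-methoxyphenylallene), via propargylic amine 7 (not isolated)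
Conditions: (CH2O)n (2.5 equiv), Cy2NH (1.8 equiv), CuI (0.5 equiv), 1,4-dioxane, 100 °C
Reagents that add atoms: paraformaldehyde, as formaldehyde (C=O)
Why: Crabbé homologation, in which a copper-mediated Mannich-type coupling of alkyne, formaldehyde and amine gives 7, and hydride transfer from an N–CH of 7 to the alkyne carbon (retro-imino-ene) releases the terminal allene and the imine.

Step 5
Reactants: 5 2,6-dihydroxy-3-iodo-4-methoxy-5-methylbenzaldehyde; 8 1-methoxy-4-(propa-1,2-dien-1-yl)benzene
Product: 9 (3E)-7-hydroxy-5-methoxy-3-(4-methoxybenzylidene)-6-methyl-4-oxo-3,4-dihydro-2H-chromene-8-carbaldehyde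
Conditions: Pd(OAc)2 (5 mol %), dppb (5 mol %), i-Pr2NEt (3 equiv), 8 (2 equiv), CO (20 atm), 1,4-dioxane, 100 °C
Reagents that add atoms: carbon monoxide ([C-]#[O+])
Why: Zerovalent palladium (from Pd(OAc)2 and the bisphosphine dppb) inserts into the C–I bond of 5 at the future C4a, CO insertion gives an aroylpalladium species whose acyl carbon becomes C4, and carbopalladation of allene 8 at its central carbon forms C3–C4 and a 2-aroyl-π-allylpalladium unit. The phenoxide oxygen on the neighbouring ring carbon (future O1) then attacks the unsubstituted CH2 terminus (O1–C2), so that ring C closes as a six-membered ring by intramolecular allylic substitution and zerovalent palladium is released. The closest known reaction type is the palladium-catalysed carbonylative annulation of o-iodophenols with allenes to 3-methylene- and 3-alkylidenechroman-4-ones. The site on ring A needs no control: iodine marks C4a, and the only hydroxyl ortho to it is the C8a–OH (the other ortho group is the C5 methoxy), so the C7–OH cannot cyclise. The selectivity that is needed is attack at the CH2 terminus and not at the benzylic terminus of the π-allyl unit; the aryl group favours the less hindered, conjugated product, and a branched ether would hold an acidic, acyl-stabilised phenoxide as leaving group, so it should re-ionise on palladium and drain to the benzylidene isomer, with the CO pressure suppressing allene insertion before carbonylation. No stereocentre is formed; the E alkene is the thermodynamic one, and a Z isomer would converge in step 6.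

Step 6
Reactants: 9 (3E)-7-hydroxy-5-methoxy-3-(4-methoxybenzylidene)-6-methyl-4-oxo-3,4-dihydro-2H-chromene-8-carbaldehyde
Product: 10 7-hydroxy-5-methoxy-3-(4-methoxybenzyl)-6-methyl-4-oxo-4H-chromene-8-carbaldehyde (target)
Conditions: RhCl3·3H2O (10 mol %), EtOH, 78 °C
Reagents that add atoms: none
Why: rhodium-catalysed alkene isomerisation, in which a rhodium hydride formed from RhCl3·3H2O in ethanol adds across the exocyclic C3=CH bond and β-hydride elimination toward C2–H moves the double bond into ring C, a shift known for 3-benzylidenechroman-4-ones and driven by formation of the conjugated 4-pyranone, under conditions that are neutral toward the chelated phenol–aldehyde pair and the aryl methyl ethers.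

**Compound list**
1 | 2-methylphloroglucinol (2,4,6-trihydroxytoluene) | Cc1c(O)cc(O)cc1O | starting material
2 | (2,4,6-trihydroxy-3-methylbenzylidene)dimethylammonium chloride (not isolated) | C[N+](C)=Cc1c(O)cc(O)c(C)c1O.[Cl-] | intermediate
3 | 2,4,6-trihydroxy-3-methylbenzaldehyde | Cc1c(O)cc(O)c(C=O)c1O | intermediate
4 | 2,6-dihydroxy-4-methoxy-3-methylbenzaldehyde | COc1cc(O)c(C=O)c(O)c1C | intermediate
5 | 2,6-dihydroxy-3-iodo-4-methoxy-5-methylbenzaldehyde | COc1c(I)c(O)c(C=O)c(O)c1C | intermediate
6 | 4-ethynylanisole (1-ethynyl-4-methoxybenzene) | COc1ccc(C#C)cc1 | starting material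
7 | N-cyclohexyl-N-[3-(4-methoxyphenyl)prop-2-yn-1-yl]cyclohexanamine (not isolated) | COc1ccc(C#CCN(C2CCCCC2)C2CCCCC2)cc1 | intermediate
8 | 1-methoxy-4-(propa-1,2-dien-1-yl)benzene | COc1ccc(C=C=C)cc1 | intermediate
9 | (3E)-7-hydroxy-5-methoxy-3-(4-methoxybenzylidene)-6-methyl-4-oxo-3,4-dihydro-2H-chromene-8-carbaldehyde | COc1ccc(/C=C2\COc3c(C=O)c(O)c(C)c(OC)c3C2=O)cc1 | intermediate
10 | 7-hydroxy-5-methoxy-3-(4-methoxybenzyl)-6-methyl-4-oxo-4H-chromene-8-carbaldehyde | COc1ccc(Cc2coc3c(C=O)c(O)c(C)c(OC)c3c2=O)cc1 | target

Total step count: 6. Longest linear sequence: 5 steps (steps 1, 2, 3, 5, 6); step 4 is a one-step branch.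

**Steps most likely to fail**

1. Step 5 (key step). Ring closure at the benzylic terminus of the π-allyl unit may fail to equilibrate to the conjugated isomer. Other failure modes are allene insertion before CO uptake, intermolecular acylation of a phenoxide by the aroylpalladium species, and loss of iodine by reduction. Fallback, which replaces the carbonylative annulation by acylation and one-carbon insertion and sets out from 4: Friedel–Crafts acylation of 4 at its free ring carbon with 3-(4-methoxyphenyl)propanoic acid in BF3·OEt2 at 80 °C would give the dihydrochalcone 2,6-dihydroxy-4-methoxy-3-[3-(4-methoxyphenyl)propanoyl]-5-methylbenzaldehyde F1. Treatment of F1 with DMF, MsCl and BF3·OEt2 at 70 °C (Vilsmeier-type aminomethylenation of the ketone CH2) would give the enaminone 3-[(2E)-3-(dimethylamino)-2-(4-methoxybenzyl)prop-2-enoyl]-2,6-dihydroxy-4-methoxy-5-methylbenzaldehyde F2, not isolated. In F2 the C8a–OH, the only hydroxyl ortho to the ketone, displaces dimethylamine and closes ring C, so the fallback comes back to the route at 10.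

2. Step 2. Site selectivity between the three phenols may be lost, with methylation at an ortho hydroxyl or double methylation. Fallback, which replaces selective alkylation by exhaustive alkylation and chelation-controlled dealkylation and sets out from 3: methylation of all three hydroxyls (MeI in excess, K2CO3, DMF, 40 °C) would give 2,4,6-trimethoxy-3-methylbenzaldehyde F3. AlCl3 (4 equiv, CH2Cl2, 25 → 40 °C) would then cleave the two methoxy groups ortho to the formyl group through the aluminium chelate and leave the para methoxy group, so the fallback comes back to the route at 4.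

3. Step 6. The double-bond shift may stay incomplete, or the formyl group may suffer acetal formation or decarbonylation on rhodium. Fallback, which replaces the isomerisation by reduction and dehydrogenation and sets out from 9: hydrogenation of the benzylidene double bond (H2 1 atm, 5% Pd/C, EtOAc, 25 °C, stopped after one equivalent) would give racemic 7-hydroxy-5-methoxy-3-(4-methoxybenzyl)-6-methyl-4-oxo-3,4-dihydro-2H-chromene-8-carbaldehyde F4. Aerobic dehydrogenation of F4 with Pd(O2CCF3)2 (divalent palladium, 10 mol %) in DMSO under O2 at 80 °C, through a palladium enolate at C3 and β-hydride elimination from C2, would then form the C2=C3 bond, so the fallback comes back to the route at 10.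

**Further compounds**
F1 | step 5 | 2,6-dihydroxy-4-methoxy-3-[3-(4-methoxyphenyl)propanoyl]-5-methylbenzaldehyde | COc1ccc(CCC(=O)c2c(O)c(C=O)c(O)c(C)c2OC)cc1
F2 | step 5 | 3-[(2E)-3-(dimethylamino)-2-(4-methoxybenzyl)prop-2-enoyl]-2,6-dihydroxy-4-methoxy-5-methylbenzaldehyde | COc1ccc(C/C(=C\N(C)C)C(=O)c2c(O)c(C=O)c(O)c(C)c2OC)cc1
F3 | step 2 | 2,4,6-trimethoxy-3-methylbenzaldehyde | COc1cc(OC)c(C=O)c(OC)c1C
F4 | step 6 | 7-hydroxy-5-methoxy-3-(4-methoxybenzyl)-6-methyl-4-oxo-3,4-dihydro-2H-chromene-8-carbaldehyde (racemic) | COc1ccc(CC2COc3c(C=O)c(O)c(C)c(OC)c3C2=O)cc1
A1 | direct plan | comenic acid (5-hydroxy-4-oxo-4H-pyran-2-carboxylic acid) | O=C(O)c1cc(=O)c(O)co1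
A2 | direct plan | methyl 5-(4-methoxybenzyl)-4-oxo-4H-pyran-2-carboxylate | COC(=O)c1cc(=O)c(Cc2ccc(OC)cc2)co1
A3 | direct plan | 2-(2-diazoacetyl)-5-(4-methoxybenzyl)-4H-pyran-4-one | COc1ccc(Cc2coc(C(=O)C=[N+]=[N-])cc2=O)cc1
A4 | direct plan | triisopropyl(prop-1-yn-1-yloxy)silane | CC#CO[Si](C(C)C)(C(C)C)C(C)C
A5 | direct plan | 5-hydroxy-3-(4-methoxybenzyl)-6-methyl-7-[(triisopropylsilyl)oxy]-4H-chromen-4-one | COc1ccc(Cc2coc3cc(O[Si](C(C)C)(C(C)C)C(C)C)c(C)c(O)c3c2=O)cc1
A6 | direct plan | 7-hydroxy-5-methoxy-3-(4-methoxybenzyl)-6-methyl-4H-chromen-4-one | COc1ccc(Cc2coc3cc(O)c(C)c(OC)c3c2=O)cc1
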